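**Strategy.** The target is cut between C2 (the CH2 beside the ketone on the short arm) and the C3 carbonyl carbon (heptan-3-one numbering). The C3 ketone and the C5 hydroxyl, a 1,3-related pair, are stored in one strained ring: an (S)-4-substituted oxetan-2-one whose carbonyl is C3 and whose ring oxygen is the C5 oxygen. C2 arrives as the lithium enolate of a benzyl 3-arylpropanoate, whose ester is a traceless activating group. One Claisen-type acylation forms C2–C3, opens the ring and frees the C5–OH without a protecting group on it. Both halves come from dihydroferulic acid, and a single hydrogenolysis removes three benzyl groups and CO2.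

Key step: step 4

Remark: locants C1–C7 are those of the heptan-3-one chain of the target. C2 of compound 8 is configurationally labile, is expected as both epimers and is drawn without configuration, since step 5 removes it.

**Step 1**
Reactants: 1 3-(4-hydroxy-3-methoxyphenyl)propanoic acid (dihydroferulic acid)
Product: 2 benzyl 3-[4-(benzyloxy)-3-methoxyphenyl]propanoate
Conditions: BnBr (2.4 equiv), K2CO3, DMF, 60 °C
Reagents that add atoms: benzyl bromide, BrCc1ccccc1
Why: Under K2CO3 both the phenoxide (Williamson ether synthesis) and the carboxylate (SN2 esterification) should be benzylated in one operation, which supplies the enolate precursor for step 4 and the substrate for step 2.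

**Step 2**
Reactants: 2 benzyl 3-[4-(benzyloxy)-3-methoxyphenyl]propanoate
Product: 3 3-[4-(benzyloxy)-3-methoxyphenyl]propanal
Conditions: DIBAL-H (1.05 equiv), CH2Cl2, −78 °C; MeOH, then aq. Rochelle salt
Reagents that add atoms: none
Why: Partial ester reduction with DIBAL-H: the tetrahedral aluminium hemiacetal should persist at −78 °C and release the aldehyde only on work-up, and the aryl ethers are inert to the hydride.

**Step 3**
Reactants: 3 3-[4-(benzyloxy)-3-methoxyphenyl]propanal; 4 acetyl bromide
Product: 6 (4S)-4-{2-[4-(benzyloxy)-3-methoxyphenyl]ethyl}oxetan-2-one, via ketene 5 (not isolated)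
Conditions: iPr2NEt, chiral Al(III)–triamine bis(triflamide) catalyst (10 mol %), CH2Cl2, −50 °C
Reagents that add atoms: none
Why: Acyl halide–aldehyde cyclocondensation (a Lewis acid-catalysed formal [2+2] ketene–aldehyde cycloaddition): iPr2NEt turns 4 into ketene 5, which should add to the Re face of the aldehyde held on the chiral Al(III) centre, so that ring C4 (the later C5) is set as (S); the catalyst enantiomer chosen (ligand from L-valinol) is the one that gives (S)-4-(2-arylethyl)oxetan-2-ones from 3-arylpropanals.

**Step 4**
Reactants: 2 benzyl 3-[4-(benzyloxy)-3-methoxyphenyl]propanoate (2.2 equiv); 6 (4S)-4-{2-[4-(benzyloxy)-3-methoxyphenyl]ethyl}oxetan-2-one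
Product: 8 benzyl (5S)-7-[4-(benzyloxy)-3-methoxyphenyl]-2-{[4-(benzyloxy)-3-methoxyphenyl]methyl}-5-hydroxy-3-oxoheptanoate (both C2 epimers), via lithium ester enolate 7 (not isolated)
Conditions: LDA (2.1 equiv), THF, −78 °C; then 6 (1.0 equiv), −78 °C; AcOH, −78 °C
Reagents that add atoms: none
Why: The lithium enolate 7 adds to the strained lactone carbonyl of 6 and the tetrahedral intermediate collapses by acyl C–O cleavage, which forms the C2–C3 bond and releases the C5 oxygen as its lithium alkoxide. The closest known reaction type is the Claisen acylation of lithium ester enolates by β-lactones (or β-hydroxy esters), which gives δ-hydroxy-β-keto esters. No ring is closed; the four-membered ring is opened and its strain drives the step. C5 keeps its (S) configuration because its C–O bond is never broken, while the new centre at C2 forms as a mixture of epimers that the decarboxylation in step 5 erases. The step needs acyl rather than alkyl C–O attack and addition rather than α-deprotonation of 6: the hard lithium enolate at −78 °C and the secondary, SN2-reluctant ring C4 should secure the first, the high carbonyl electrophilicity of the strained ring the second. Over-addition and retro-aldol cleavage are blocked because the product is at once deprotonated to its β-keto ester enolate by the excess of 7.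

**Step 5**
Reactants: 8 benzyl (5S)-7-[4-(benzyloxy)-3-methoxyphenyl]-2-{[4-(benzyloxy)-3-methoxyphenyl]methyl}-5-hydroxy-3-oxoheptanoate
Product: 10 (5S)-5-hydroxy-1,7-bis(4-hydroxy-3-methoxyphenyl)heptan-3-one, via β-keto acid 9 (not isolated)
Conditions: H2 (1 atm), 10% Pd/C, EtOAc–EtOH, rt; then 45 °C
Reagents that add atoms: none
Why: Hydrogenolysis over Pd/C should cleave the benzyl ester and both aryl benzyl ethers, the α-substituted β-keto acid 9 then loses CO2 through the usual six-membered transition state (which removes C2 as a stereocenter), and neither the aliphatic ketone nor the non-benzylic C5 carbinol reacts, so the (S) configuration is retained.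

**Compound list**

1 | 3-(4-hydroxy-3-methoxyphenyl)propanoic acid (dihydroferulic acid) | COc1cc(CCC(=O)O)ccc1O | starting material
2 | benzyl 3-[4-(benzyloxy)-3-methoxyphenyl]propanoate | COc1cc(CCC(=O)OCc2ccccc2)ccc1OCc1ccccc1 | intermediate
3 | 3-[4-(benzyloxy)-3-methoxyphenyl]propanal | COc1cc(CCC=O)ccc1OCc1ccccc1 | intermediate
4 | acetyl bromide | CC(=O)Br | starting material
5 | ketene (formed in the flask, not isolated) | C=C=O | intermediate
6 | (4S)-4-{2-[4-(benzyloxy)-3-methoxyphenyl]ethyl}oxetan-2-one | O=C1C[C@H](CCc2ccc(OCc3ccccc3)c(OC)c2)O1 | intermediate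
7 | lithium enolate of 2, lithium 1-(benzyloxy)-3-[4-(benzyloxy)-3-methoxyphenyl]prop-1-en-1-olate (not isolated) | COc1cc(CC=C([O-])OCc2ccccc2)ccc1OCc1ccccc1.[Li+] | intermediate
8 | benzyl (5S)-7-[4-(benzyloxy)-3-methoxyphenyl]-2-{[4-(benzyloxy)-3-methoxyphenyl]methyl}-5-hydroxy-3-oxoheptanoate (both C2 epimers) | COc1cc(CC(C(=O)OCc2ccccc2)C(=O)C[C@@H](O)CCc2ccc(OCc3ccccc3)c(OC)c2)ccc1OCc1ccccc1 | intermediate
9 | (5S)-5-hydroxy-7-(4-hydroxy-3-methoxyphenyl)-2-[(4-hydroxy-3-methoxyphenyl)methyl]-3-oxoheptanoic acid (not isolated) | COc1cc(CC(C(=O)O)C(=O)C[C@@H](O)CCc2ccc(O)c(OC)c2)ccc1O | intermediate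
10 | (5S)-5-hydroxy-1,7-bis(4-hydroxy-3-methoxyphenyl)heptan-3-one | COc1cc(CCC(=O)C[C@@H](O)CCc2ccc(O)c(OC)c2)ccc1O | target

**Step count.** Total: 5 steps. Longest linear sequence: 5 steps (1 → 2 → 3 → 6 → 8 → 10); ester 2 from step 1 is used a second time in step 4, so no branch adds steps.

**Steps most likely to fail**

Step 4 (key step). Proton transfer from ring C3 of the lactone to the basic, α-branched enolate may compete with acylation. The enolate may also condense with itself, or the product may close onto its own benzyl ester on warming, which would block the decarboxylative endgame. The fallback sets out from 6 and returns at 10, forming the same C2–C3 bond by a Weinreb ketone synthesis. Lactone 6 is opened with MeNH(OMe)·HCl and Me2AlCl (CH2Cl2, 0 °C) to (3S)-5-[4-(benzyloxy)-3-methoxyphenyl]-3-hydroxy-N-methoxy-N-methylpentanamide F1. In parallel, commercial 2-(4-hydroxy-3-methoxyphenyl)ethanol is O-benzylated (BnBr, K2CO3, acetone) to 2-[4-(benzyloxy)-3-methoxyphenyl]ethanol F2, brominated by an Appel reaction (CBr4, PPh3) to 1-(benzyloxy)-4-(2-bromoethyl)-2-methoxybenzene F3, and converted with Mg in THF into {2-[4-(benzyloxy)-3-methoxyphenyl]ethyl}magnesium bromide F4. Three equivalents of F4 added to F1 (THF, 0 °C) should give, through the chelated tetrahedral intermediate, (5S)-1,7-bis[4-(benzyloxy)-3-methoxyphenyl]-5-hydroxyheptan-3-one F5. Hydrogenolysis (H2, Pd/C) then returns to the route at 10.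

Step 3. The Lewis-basic aryl ethers may bind the aluminium catalyst, or ketene may dimerise faster than it is captured, leading to low conversion or poor facial selectivity. The fallback sets out from 3 and returns at 6. A Roskamp reaction of 3 with ethyl diazoacetate (SnCl2 cat., CH2Cl2) should give ethyl 5-[4-(benzyloxy)-3-methoxyphenyl]-3-oxopentanoate F6. Noyori hydrogenation with RuCl2[(S)-BINAP] (H2, EtOH, 50 °C) should deliver ethyl (3S)-5-[4-(benzyloxy)-3-methoxyphenyl]-3-hydroxypentanoate F7; (S)-BINAP is expected to give the (S)-alcohol, and the benzyl ether survives. LiOH (THF–H2O) gives (3S)-5-[4-(benzyloxy)-3-methoxyphenyl]-3-hydroxypentanoic acid F8. Lactonisation by carboxyl activation (PhSO2Cl, pyridine, 0 °C) leaves the C–O bond at the stereocenter untouched and returns 6.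

Step 2. The aluminium hemiacetal may collapse before the quench, so that over-reduction to the primary alcohol accompanies unreacted ester. The fallback sets out from 2 and returns at 3. Full reduction with LiAlH4 (THF, 0 °C) gives 3-[4-(benzyloxy)-3-methoxyphenyl]propan-1-ol F9, and Dess–Martin oxidation (CH2Cl2, rt) gives 3.

**Further compounds**

F1 | step 4 | (3S)-5-[4-(benzyloxy)-3-methoxyphenyl]-3-hydroxy-N-methoxy-N-methylpentanamide | CON(C)C(=O)C[C@@H](O)CCc1ccc(OCc2ccccc2)c(OC)c1
F2 | step 4 | 2-[4-(benzyloxy)-3-methoxyphenyl]ethanol | COc1cc(CCO)ccc1OCc1ccccc1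
F3 | step 4 | 1-(benzyloxy)-4-(2-bromoethyl)-2-methoxybenzene | COc1cc(CCBr)ccc1OCc1ccccc1
F4 | step 4 | {2-[4-(benzyloxy)-3-methoxyphenyl]ethyl}magnesium bromide | COc1cc(CC[Mg]Br)ccc1OCc1ccccc1
F5 | step 4 | (5S)-1,7-bis[4-(benzyloxy)-3-methoxyphenyl]-5-hydroxyheptan-3-one | COc1cc(CCC(=O)C[C@@H](O)CCc2ccc(OCc3ccccc3)c(OC)c2)ccc1OCc1ccccc1
F6 | step 3 | ethyl 5-[4-(benzyloxy)-3-methoxyphenyl]-3-oxopentanoate | CCOC(=O)CC(=O)CCc1ccc(OCc2ccccc2)c(OC)c1
F7 | step 3 | ethyl (3S)-5-[4-(benzyloxy)-3-methoxyphenyl]-3-hydroxypentanoate | CCOC(=O)C[C@@H](O)CCc1ccc(OCc2ccccc2)c(OC)c1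
F8 | step 3 | (3S)-5-[4-(benzyloxy)-3-methoxyphenyl]-3-hydroxypentanoic acid | OC(=O)C[C@@H](O)CCc1ccc(OCc2ccccc2)c(OC)c1
F9 | step 2 | 3-[4-(benzyloxy)-3-methoxyphenyl]propan-1-ol | COc1cc(CCCO)ccc1OCc1ccccc1
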